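**Retrosynthetic overview**
- The target is an unbranched C19 acid with a single ring, a furan attached through C2' to C19. Only C2–C4 separate the C5≡C6 triple bond from the C1 carboxyl, so C1–C6 is the skeleton of hex-5-ynoic acid. The sp carbon C6 is bonded to an unhindered primary carbon, C7.
- Last bond made: C6–C7. The acetylide carbon of doubly lithiated, unprotected hex-5-ynoic acid displaces bromide from 2-(13-bromotridecyl)furan.
- Earlier bond: C19–C2'. 2-Lithiofuran is alkylated by excess 1,13-dibromotridecane, which is made from tridecanedioic acid by reduction and bromination.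
- No ring is formed. The furan is bought intact and meets only basic or briefly cold acidic media.

Key step: step 4

Remark: the SMILES carries no stereodescriptor, and the structure has no stereocentre and no acyclic C=C bond, so no stereocontrol is needed. Chain atoms are numbered C1 (carboxyl) to C19 and furan atoms O1', C2'–C5'.

Step 1
Reactants: 1 tridecanedioic acid
Product: 2 tridecane-1,13-diol
Conditions: BH3·THF (3 equiv), THF, 0 °C → rt; then H2O, extraction with warm EtOAc
Reagents that add atoms: none
Why: Borane reduction of carboxylic acids, in which each CO2H reacts through an acyloxyborane that collapses to the borate of the primary alcohol, and the saturated chain offers nothing else to reduce.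

Step 2
Reactants: 2 tridecane-1,13-diol
Product: 3 1,13-dibromotridecane
Conditions: 48% aq. HBr (excess), conc. H2SO4, reflux
Reagents that add atoms: hydrogen bromide, Br
Why: Acid-mediated SN2 substitution of primary alcohols (O-protonation, then displacement of water by bromide) is the classical preparation of α,ω-dibromoalkanes, and the two remote unbranched termini should react independently without rearrangement.

Step 3
Reactants: 4 furan; 3 1,13-dibromotridecane
Product: 6 2-(13-bromotridecyl)furan, via 2-lithiofuran 5 (not isolated)
Conditions: 4 (1.2 equiv), n-BuLi (1.0 equiv), THF, −78 → 0 °C; cannulated slowly into 3 (3.0 equiv), THF, 0 °C → rt; chromatography (hexanes), recovered 3 recycled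
Reagents that add atoms: none
Why: α-Lithiation of furan followed by SN2 alkylation with a primary bromide is a standard entry to 2-alkylfurans, and inverse addition of 5 to a threefold excess of 3 should leave the second C–Br bond largely untouched.

Step 4
Reactants: 7 hex-5-ynoic acid; 6 2-(13-bromotridecyl)furan
Product: 10 19-(furan-2-yl)nonadec-5-ynoic acid, via lithium 6-lithiohex-5-ynoate 8 (not isolated), via lithium 19-(furan-2-yl)nonadec-5-ynoate 9 (not isolated)
Conditions: 7 (1.5 equiv), n-BuLi (2.9 equiv), THF/HMPA (4:1), −78 → 0 °C; then 6 (1.0 equiv), 0 °C → rt; then 1 M HCl, 0 °C, to pH 3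
Reagents that add atoms: none
Why: One equivalent of n-BuLi turns the CO2H of 7 into its lithium salt and the next removes the sp C–H in preference to a C2–H, giving 8, whose acetylide carbon C6 displaces bromide from C7 of 6 by SN2 while HMPA loosens the lithium aggregates. The closest known reaction type is the alkylation of dilithiated ω-alkynoic acids with primary alkyl bromides in THF/HMPA or THF/DMPU. Only the C6–C7 bond is formed, so no ring is closed and no stereocentre is created. The step needs C- over O-alkylation and substitution over E2, which should follow because the charge-localised acetylide is far more nucleophilic than the delocalised, lithium-bound carboxylate and because the bromide is primary with no branching at C8. Keeping n-BuLi just under two equivalents per 7 leaves no free alkyllithium to add to the carboxylate or to metalate furan C5'–H, a proton the acetylide is too weak a base to remove. Brief cold acidification protonates 9 to 10 without hydrolysing the acid-sensitive furan, and surplus 7 is removed by aqueous washing and chromatography.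

**Compound list**
1 | tridecanedioic acid | OC(=O)CCCCCCCCCCCC(=O)O | starting material
2 | tridecane-1,13-diol | OCCCCCCCCCCCCCO | intermediate
3 | 1,13-dibromotridecane | BrCCCCCCCCCCCCCBr | intermediate
4 | furan | c1ccoc1 | starting material
5 | 2-lithiofuran | [Li]c1ccco1 | intermediate
6 | 2-(13-bromotridecyl)furan | BrCCCCCCCCCCCCCc1ccco1 | intermediate
7 | hex-5-ynoic acid | C#CCCCC(=O)O | starting material
8 | lithium 6-lithiohex-5-ynoate (dilithiated hex-5-ynoic acid) | [Li]C#CCCCC(=O)O[Li] | intermediate
9 | lithium 19-(furan-2-yl)nonadec-5-ynoate | [Li]OC(=O)CCCC#CCCCCCCCCCCCCCc1ccco1 | intermediate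
10 | 19-(furan-2-yl)nonadec-5-ynoic acid | O=C(O)CCCC#CCCCCCCCCCCCCCc1ccco1 | target

Total step count: 4
Longest linear sequence: 4 steps (1 → 2 → 3 → 6 → 10)

**Steps most likely to fail**

1. Step 4.
- Risk: the dilithio salt may be poorly soluble and strongly aggregated, making the displacement slow. Loss of HBr from the bromide by E2, alkylation through the carboxylate oxygen, or butyl addition to the carboxylate after a small overcharge of base could then compete.
- Fallback: the acid is masked as a bridged orthoester, so that a soluble monolithium acetylide makes the same C6–C7 bond. The sequence sets out from 7 and uses 6 as electrophile.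
- Esterification of 7 with 3-methyl-3-oxetanemethanol (CC1(CO)COC1; DCC, DMAP, CH2Cl2) should give (3-methyloxetan-3-yl)methyl hex-5-ynoate F1.
- Catalytic BF3·OEt2 (CH2Cl2, −15 °C, Et3N quench) should rearrange this to 4-methyl-1-(pent-4-yn-1-yl)-2,6,7-trioxabicyclo[2.2.2]octane F2.
- n-BuLi (THF, −78 °C) converts it into 1-(5-lithiopent-4-yn-1-yl)-4-methyl-2,6,7-trioxabicyclo[2.2.2]octane F3.
- Alkylation by 6 in THF/HMPA should give 1-[18-(furan-2-yl)octadec-4-yn-1-yl]-4-methyl-2,6,7-trioxabicyclo[2.2.2]octane F4.
- Aqueous NaHSO4 in DME at 0 °C opens the orthoester to 3-hydroxy-2-(hydroxymethyl)-2-methylpropyl 19-(furan-2-yl)nonadec-5-ynoate F5.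
- LiOH (THF/H2O) saponifies this ester. The route is rejoined at 9, which is acidified to 10 as in step 4.

2. Step 3.
- Risk: alkylation may occur at both chain ends despite the excess of dibromide. The product may also co-elute with the large amount of equally non-polar unreacted dibromide during purification.
- Fallback: the two chain ends are differentiated before the furan is introduced. The sequence sets out from 2.
- Monobromination (48% aq. HBr, 1.1 equiv, toluene, reflux) should give 13-bromotridecan-1-ol F6.
- Silylation (TBSCl, imidazole, DMF) should give [(13-bromotridecyl)oxy](tert-butyl)dimethylsilane F7.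
- This bromide alkylates 5 (THF, 0 °C → rt) to tert-butyl{[13-(furan-2-yl)tridecyl]oxy}dimethylsilane F8, which is easily separated by polarity.
- TBAF (THF) releases 13-(furan-2-yl)tridecan-1-ol F9.
- An Appel bromination (CBr4, PPh3, CH2Cl2, 0 °C) returns to the route at 6.

3. Step 2.
- Risk: substitution may be incomplete in the two-phase hot acid medium, and intermolecular ether formation or charring of the molten diol may occur.
- Fallback: activation and displacement are carried out under non-acidic conditions. The sequence sets out from 2.
- MsCl and Et3N (CH2Cl2, 0 °C) should give tridecane-1,13-diyl dimethanesulfonate F10.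
- LiBr in refluxing acetone displaces both sulfonates, returning to the route at 3.

**Further compounds**
F1 | step 4 | (3-methyloxetan-3-yl)methyl hex-5-ynoate | C#CCCCC(=O)OCC1(C)COC1
F2 | step 4 | 4-methyl-1-(pent-4-yn-1-yl)-2,6,7-trioxabicyclo[2.2.2]octane | C#CCCCC12OCC(C)(CO1)CO2
F3 | step 4 | 1-(5-lithiopent-4-yn-1-yl)-4-methyl-2,6,7-trioxabicyclo[2.2.2]octane | [Li]C#CCCCC12OCC(C)(CO1)CO2
F4 | step 4 | 1-[18-(furan-2-yl)octadec-4-yn-1-yl]-4-methyl-2,6,7-trioxabicyclo[2.2.2]octane | CC12COC(CCCC#CCCCCCCCCCCCCCc3ccco3)(OC1)OC2
F5 | step 4 | 3-hydroxy-2-(hydroxymethyl)-2-methylpropyl 19-(furan-2-yl)nonadec-5-ynoate | OCC(C)(CO)COC(=O)CCCC#CCCCCCCCCCCCCCc1ccco1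
F6 | step 3 | 13-bromotridecan-1-ol | OCCCCCCCCCCCCCBr
F7 | step 3 | [(13-bromotridecyl)oxy](tert-butyl)dimethylsilane | CC(C)(C)[Si](C)(C)OCCCCCCCCCCCCCBr
F8 | step 3 | tert-butyl{[13-(furan-2-yl)tridecyl]oxy}dimethylsilane | CC(C)(C)[Si](C)(C)OCCCCCCCCCCCCCc1ccco1
F9 | step 3 | 13-(furan-2-yl)tridecan-1-ol | OCCCCCCCCCCCCCc1ccco1
F10 | step 2 | tridecane-1,13-diyl dimethanesulfonate | CS(=O)(=O)OCCCCCCCCCCCCCOS(C)(=O)=O
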